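The tetrahydropyran is cut at the bond between ring carbon C2 and the trioxygenated aryl ring. With C4 as a ketone, C2 is the β-carbon of a cyclic vinylogous ester, so an enantiopure 2-substituted 2,3-dihydro-4H-pyran-4-one (one catalytic hetero-Diels–Alder step from the guaiacyl propanal) accepts the arylboronic acid in a rhodium-catalysed 1,4-addition. The same β-alkoxy ketone relationship makes the benzylic C2–O1 bond reversible under acid, so the kinetic 2,6-trans adduct is equilibrated in the same operation to the 2,6-cis ketone, the C6 stereocentre dictating C2. Equatorial hydride delivery then sets the axial C4 oxygen, and acetylation and global hydrogenolysis finish the route.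

Key step: step 7

Assumption: the BINOL–Ti(IV) catalyst is taken to show the same facial sense towards the siloxydiene as in allyl transfer, so that the (R)-ligand leads to the (S)-dihydropyranone; if the sense is opposite, the (S)-ligand is used.

Step 1
Reactants: 1 4-(3-hydroxypropyl)-2-methoxyphenol (dihydroconiferyl alcohol)
Product: 2 3-[4-(benzyloxy)-3-methoxyphenyl]propan-1-ol
Conditions: BnBr (1.1 equiv), K2CO3, acetone, reflux
Reagents that add atoms: benzyl bromide, BrCc1ccccc1
Why: Williamson ether synthesis in which carbonate deprotonates only the phenol, so the primary alcohol should stay free.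

Step 2
Reactants: 2 3-[4-(benzyloxy)-3-methoxyphenyl]propan-1-ol
Product: 3 3-[4-(benzyloxy)-3-methoxyphenyl]propanal
Conditions: Dess–Martin periodinane, CH2Cl2, 0 °C to rt
Reagents that add atoms: none
Why: Dess–Martin oxidation stops cleanly at the aldehyde and tolerates the benzyl ether and the electron-rich arene.

Step 3
Reactants: 3 3-[4-(benzyloxy)-3-methoxyphenyl]propanal, 4 (E)-1-methoxy-3-(trimethylsilyloxy)buta-1,3-diene (Danishefsky's diene)
Product: 6 (S)-2-{2-[4-(benzyloxy)-3-methoxyphenyl]ethyl}-2,3-dihydro-4H-pyran-4-one, via silylated Mukaiyama aldol adduct 5 (not isolated)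
Conditions: (R)-BINOL (20 mol%), Ti(OiPr)4 (10 mol%), 4 Å MS, Et2O, −20 °C; then TFA, CH2Cl2, 0 °C
Reagents that add atoms: none
Why: Keck-type catalytic asymmetric hetero-Diels–Alder reaction (Mukaiyama aldol addition, then acid cyclisation with loss of methanol), in which the (R)-BINOL–titanium Lewis acid differentiates the aldehyde faces and so sets the (S) stereocentre that becomes C6 of the target.

Step 4
Reactants: 7 5-bromo-2-hydroxy-3-methoxybenzaldehyde
Product: 9 5-bromo-3-methoxybenzene-1,2-diol, via aryl formate 8 (not isolated)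
Conditions: 30% H2O2, aq. NaOH (1 equiv), 0 °C to rt, N2; then dilute HCl
Reagents that add atoms: hydrogen peroxide, OO
Why: Dakin oxidation, in which hydroperoxide adds to the ortho-hydroxy aldehyde, the electron-rich aryl group migrates to oxygen and the formate 8 is hydrolysed in situ to the catechol.

Step 5
Reactants: 9 5-bromo-3-methoxybenzene-1,2-diol
Product: 10 1,2-bis(benzyloxy)-5-bromo-3-methoxybenzene
Conditions: BnBr (2.3 equiv), K2CO3, DMF, 60 °C
Reagents that add atoms: benzyl bromide, BrCc1ccccc1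
Why: Double Williamson etherification of both catechol hydroxyls, which also removes the air sensitivity of the free catechol.

Step 6
Reactants: 10 1,2-bis(benzyloxy)-5-bromo-3-methoxybenzene
Product: 13 [3,4-bis(benzyloxy)-5-methoxyphenyl]boronic acid, via aryllithium 11 (not isolated), via lithium triisopropyl arylborate 12 (not isolated)
Conditions: n-BuLi, THF, −78 °C; B(OiPr)3, −78 °C to rt; 1 M HCl
Reagents that add atoms: triisopropyl borate, CC(C)OB(OC(C)C)OC(C)C; water, O
Why: Bromine–lithium exchange followed by electrophilic borylation and hydrolysis, with the ethers inert at −78 °C and the position of boron fixed by the bromide.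

Step 7
Reactants: 6 (S)-2-{2-[4-(benzyloxy)-3-methoxyphenyl]ethyl}-2,3-dihydro-4H-pyran-4-one, 13 [3,4-bis(benzyloxy)-5-methoxyphenyl]boronic acid
Product: 15 (2S,6S)-2-[3,4-bis(benzyloxy)-5-methoxyphenyl]-6-{2-[4-(benzyloxy)-3-methoxyphenyl]ethyl}tetrahydro-4H-pyran-4-one, via 2,6-trans ketone 14 (not isolated)
Conditions: [Rh(OH)(cod)]2 (3 mol%), dioxane/H2O 10:1, 40 °C; then aqueous work-up, crude in CH2Cl2, TsOH·H2O (0.2 equiv), rt to 40 °C
Reagents that add atoms: none
Why: Hayashi–Miyaura 1,4-addition: the aryl group passes from boron to Rh(I), adds to the β-carbon of the vinylogous ester (C6 of 6) along the axial trajectory anti to the side chain, and the oxa-π-allyl rhodium is protonated by water to give the kinetic 2,6-trans ketone 14. TsOH then opens the benzylic C–O bond by retro-oxa-Michael reaction to a hydroxy aryl enone, and the tetrahydropyran ring closes again by 6-endo-trig oxa-Michael addition through a chair transition state. The closest known reaction types are rhodium-catalysed arylboronic acid additions to 2-substituted 2,3-dihydro-4H-pyran-4-ones and the acid-mediated trans-to-cis equilibration of 2,6-disubstituted tetrahydropyran-4-ones. The new stereocentre at the aryl-bearing carbon is set under thermodynamic control by the existing centre that carries the arylethyl chain, with both substituents equatorial in the product. The step needs ring-opening at the aryl-bearing carbon and not at the chain-bearing carbon, which would erode the enantiomeric purity; the electron-rich aryl group, which stabilises positive charge at its benzylic carbon and conjugates with the enone that forms, should secure this.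

Step 8
Reactants: 15 (2S,6S)-2-[3,4-bis(benzyloxy)-5-methoxyphenyl]-6-{2-[4-(benzyloxy)-3-methoxyphenyl]ethyl}tetrahydro-4H-pyran-4-one
Product: 16 (2S,4S,6S)-2-[3,4-bis(benzyloxy)-5-methoxyphenyl]-6-{2-[4-(benzyloxy)-3-methoxyphenyl]ethyl}tetrahydro-2H-pyran-4-ol
Conditions: L-Selectride, THF, −78 °C; then H2O
Reagents that add atoms: none
Why: Bulky hydride reduction of a conformationally locked tetrahydropyran-4-one, in which attack along the equatorial trajectory should give the axial (4S) alcohol, trans to both equatorial substituents.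

Step 9
Reactants: 16 (2S,4S,6S)-2-[3,4-bis(benzyloxy)-5-methoxyphenyl]-6-{2-[4-(benzyloxy)-3-methoxyphenyl]ethyl}tetrahydro-2H-pyran-4-ol
Product: 17 (2S,4S,6S)-2-[3,4-bis(benzyloxy)-5-methoxyphenyl]-6-{2-[4-(benzyloxy)-3-methoxyphenyl]ethyl}tetrahydro-2H-pyran-4-yl acetate
Conditions: Ac2O, pyridine, DMAP (cat.), CH2Cl2, rt
Reagents that add atoms: acetic anhydride, CC(=O)OC(C)=O
Why: DMAP-catalysed acylation of the only free hydroxyl group, with retention at C4.

Step 10
Reactants: 17 (2S,4S,6S)-2-[3,4-bis(benzyloxy)-5-methoxyphenyl]-6-{2-[4-(benzyloxy)-3-methoxyphenyl]ethyl}tetrahydro-2H-pyran-4-yl acetate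
Product: 18 (2S,4S,6S)-2-(3,4-dihydroxy-5-methoxyphenyl)-6-[2-(4-hydroxy-3-methoxyphenyl)ethyl]tetrahydro-2H-pyran-4-yl acetate (CNP0143286.2)
Conditions: H2 (1 atm), 10% Pd/C, EtOAc/MeOH, rt
Reagents that add atoms: none
Why: Catalytic hydrogenolysis cleaves the three aryl benzyl ethers under mild conditions that should leave the acetate, the methyl ethers and the cyclic benzylic ether intact.

Compound list
1 | 4-(3-hydroxypropyl)-2-methoxyphenol (dihydroconiferyl alcohol) | COc1cc(CCCO)ccc1O | starting material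
2 | 3-[4-(benzyloxy)-3-methoxyphenyl]propan-1-ol | COc1cc(CCCO)ccc1OCc1ccccc1 | intermediate
3 | 3-[4-(benzyloxy)-3-methoxyphenyl]propanal | COc1cc(CCC=O)ccc1OCc1ccccc1 | intermediate
4 | (E)-1-methoxy-3-(trimethylsilyloxy)buta-1,3-diene (Danishefsky's diene) | CO/C=C/C(=C)O[Si](C)(C)C | starting material
5 | (S,E)-7-[4-(benzyloxy)-3-methoxyphenyl]-1-methoxy-5-(trimethylsilyloxy)hept-1-en-3-one | COc1cc(CC[C@H](O[Si](C)(C)C)CC(=O)/C=C/OC)ccc1OCc1ccccc1 | intermediate
6 | (S)-2-{2-[4-(benzyloxy)-3-methoxyphenyl]ethyl}-2,3-dihydro-4H-pyran-4-one | COc1cc(CC[C@H]2CC(=O)C=CO2)ccc1OCc1ccccc1 | intermediate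
7 | 5-bromo-2-hydroxy-3-methoxybenzaldehyde | O=Cc1cc(Br)cc(OC)c1O | starting material
8 | 5-bromo-2-hydroxy-3-methoxyphenyl formate | O=COc1cc(Br)cc(OC)c1O | intermediate
9 | 5-bromo-3-methoxybenzene-1,2-diol | Oc1cc(Br)cc(OC)c1O | intermediate
10 | 1,2-bis(benzyloxy)-5-bromo-3-methoxybenzene | COc1cc(Br)cc(OCc2ccccc2)c1OCc1ccccc1 | intermediate
11 | [3,4-bis(benzyloxy)-5-methoxyphenyl]lithium | [Li]c1cc(OC)c(OCc2ccccc2)c(OCc2ccccc2)c1 | intermediate
12 | lithium [3,4-bis(benzyloxy)-5-methoxyphenyl]tri(propan-2-yloxy)borate | [Li+].CC(C)O[B-](OC(C)C)(OC(C)C)c1cc(OC)c(OCc2ccccc2)c(OCc2ccccc2)c1 | intermediate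
13 | [3,4-bis(benzyloxy)-5-methoxyphenyl]boronic acid | OB(O)c1cc(OC)c(OCc2ccccc2)c(OCc2ccccc2)c1 | intermediate
14 | (2R,6S)-2-[3,4-bis(benzyloxy)-5-methoxyphenyl]-6-{2-[4-(benzyloxy)-3-methoxyphenyl]ethyl}tetrahydro-4H-pyran-4-one (2,6-trans) | COc1cc(CC[C@H]2CC(=O)C[C@H](c3cc(OCc4ccccc4)c(OCc4ccccc4)c(OC)c3)O2)ccc1OCc1ccccc1 | intermediate
15 | (2S,6S)-2-[3,4-bis(benzyloxy)-5-methoxyphenyl]-6-{2-[4-(benzyloxy)-3-methoxyphenyl]ethyl}tetrahydro-4H-pyran-4-one (2,6-cis) | COc1cc(CC[C@H]2CC(=O)C[C@@H](c3cc(OCc4ccccc4)c(OCc4ccccc4)c(OC)c3)O2)ccc1OCc1ccccc1 | intermediate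
16 | (2S,4S,6S)-2-[3,4-bis(benzyloxy)-5-methoxyphenyl]-6-{2-[4-(benzyloxy)-3-methoxyphenyl]ethyl}tetrahydro-2H-pyran-4-ol | COc1cc(CC[C@H]2C[C@H](O)C[C@@H](c3cc(OCc4ccccc4)c(OCc4ccccc4)c(OC)c3)O2)ccc1OCc1ccccc1 | intermediate
17 | (2S,4S,6S)-2-[3,4-bis(benzyloxy)-5-methoxyphenyl]-6-{2-[4-(benzyloxy)-3-methoxyphenyl]ethyl}tetrahydro-2H-pyran-4-yl acetate | COc1cc(CC[C@H]2C[C@H](OC(C)=O)C[C@@H](c3cc(OCc4ccccc4)c(OCc4ccccc4)c(OC)c3)O2)ccc1OCc1ccccc1 | intermediate
18 | (2S,4S,6S)-2-(3,4-dihydroxy-5-methoxyphenyl)-6-[2-(4-hydroxy-3-methoxyphenyl)ethyl]tetrahydro-2H-pyran-4-yl acetate | COc1cc(CC[C@H]2C[C@H](OC(C)=O)C[C@@H](c3cc(O)c(O)c(OC)c3)O2)ccc1O | target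

Total step count: 10. Longest linear sequence: 7 steps (steps 1, 2, 3, 7, 8, 9, 10); the aryl branch (steps 4, 5, 6) joins at step 7.

Steps most likely to fail

Step 7. The acid stage may open the ring at the chain-bearing carbon as well as at the benzylic carbon, which would erode the enantiomeric purity, or the equilibrium may leave an inconvenient share of the trans isomer; the arylation of the vinylogous ester may also be sluggish. The fallback sets the aryl-bearing centre kinetically by hydrogen delivery instead of by equilibration. It sets out from 6 and 13: a palladium(II)-catalysed oxidative boron–Heck arylation (Pd(OAc)2, 1,10-phenanthroline, O2, DMF), of the kind established for chromones and cyclic enaminones, would give (S)-6-[3,4-bis(benzyloxy)-5-methoxyphenyl]-2-{2-[4-(benzyloxy)-3-methoxyphenyl]ethyl}-2,3-dihydro-4H-pyran-4-one F1. Hydrogenation of the enol ether double bond over Pd/C in the presence of 2,2'-bipyridyl, which suppresses cleavage of aryl benzyl ethers, should add hydrogen from the face opposite the side chain and so return to the route at the 2,6-cis ketone 15.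

Step 3. Facial discrimination of an unbranched aliphatic aldehyde by the BINOL–titanium catalyst may be insufficient, giving low enantiomeric excess. The fallback builds the same ring from a reagent-controlled allylation and sets out from 3. Allylboration with (+)-B-allyldiisopinocampheylborane (Et2O, −78 °C; NaOH, H2O2) would give (S)-1-[4-(benzyloxy)-3-methoxyphenyl]hex-5-en-3-ol F2. Tsuji–Wacker oxidation (PdCl2, CuCl, O2, DMF/H2O) would give (S)-6-[4-(benzyloxy)-3-methoxyphenyl]-4-hydroxyhexan-2-one F3. Condensation with DMF dimethyl acetal would give (S,E)-7-[4-(benzyloxy)-3-methoxyphenyl]-1-(dimethylamino)-5-hydroxyhept-1-en-3-one F4, and TFA would close it, with loss of dimethylamine, to return at the dihydropyranone 6.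

Step 8. Hydride delivery may not be fully selective for the equatorial trajectory, giving a mixture of C4 epimers that is hard to separate. The fallback reaches the axial acetate by inversion and sets out from 15. NaBH4 in MeOH at 0 °C, which attacks axially, would give (2S,4R,6S)-2-[3,4-bis(benzyloxy)-5-methoxyphenyl]-6-{2-[4-(benzyloxy)-3-methoxyphenyl]ethyl}tetrahydro-2H-pyran-4-ol F5, the equatorial alcohol. A Mitsunobu reaction with acetic acid (PPh3, DIAD, THF) would invert C4 and return directly at the acetate 17, bypassing 16.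

Further compounds
F1 | step 7 | (S)-6-[3,4-bis(benzyloxy)-5-methoxyphenyl]-2-{2-[4-(benzyloxy)-3-methoxyphenyl]ethyl}-2,3-dihydro-4H-pyran-4-one | COc1cc(CC[C@H]2CC(=O)C=C(c3cc(OCc4ccccc4)c(OCc4ccccc4)c(OC)c3)O2)ccc1OCc1ccccc1
F2 | step 3 | (S)-1-[4-(benzyloxy)-3-methoxyphenyl]hex-5-en-3-ol | COc1cc(CC[C@H](O)CC=C)ccc1OCc1ccccc1
F3 | step 3 | (S)-6-[4-(benzyloxy)-3-methoxyphenyl]-4-hydroxyhexan-2-one | COc1cc(CC[C@H](O)CC(C)=O)ccc1OCc1ccccc1
F4 | step 3 | (S,E)-7-[4-(benzyloxy)-3-methoxyphenyl]-1-(dimethylamino)-5-hydroxyhept-1-en-3-one | COc1cc(CC[C@H](O)CC(=O)/C=C/N(C)C)ccc1OCc1ccccc1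
F5 | step 8 | (2S,4R,6S)-2-[3,4-bis(benzyloxy)-5-methoxyphenyl]-6-{2-[4-(benzyloxy)-3-methoxyphenyl]ethyl}tetrahydro-2H-pyran-4-ol | COc1cc(CC[C@H]2C[C@@H](O)C[C@@H](c3cc(OCc4ccccc4)c(OCc4ccccc4)c(OC)c3)O2)ccc1OCc1ccccc1
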